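**Retrosynthetic overview**
1. Target 5 is the tyrosol ester of a C25 acid (acyl chain numbered from the ester carbonyl, C1). The chain is cut between C3 and C4: a primary docosyl radical (C4–C25) is added to the CH2= terminus of 2-(4-hydroxyphenyl)ethyl acrylate 3, which already carries C1–C3 and the tyrosol ester.
2. The radical is released from tricosanoic acid 4. Its carboxyl group is a traceless activating group, lost as CO2 in the same operation, so the key step should give 5 directly with the phenol unprotected.
3. Enabling feature: the ester carbonyl C1(=O)O makes C2=C3 an electron-poor alkene with an unsubstituted C3 terminus, and C4 heads an unbranched, unfunctionalised C22 chain. The 4-hydroxyphenyl ring is insulated from this site by the O–CH2–CH2 spacer.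
4. Acrylate 3 comes from tyrosol 1 and vinyl acrylate 2 by lipase-catalysed acyl transfer, selective for the primary alcohol over the phenol.
5. Ring formation: none. The only ring, the para-disubstituted benzene ring, is bought with tyrosol.

Key step: step 2

**Step 1**
Reactants: 1 tyrosol [4-(2-hydroxyethyl)phenol]; 2 vinyl acrylate
Product: 3 2-(4-hydroxyphenyl)ethyl acrylate
Conditions: Novozym 435 (immobilised Candida antarctica lipase B), 2 (3 equiv), BHT (cat.), MTBE, 40 °C; filter, evaporate
Reagents that add atoms: none
Why: Lipase-catalysed irreversible transesterification (enzymatic acyl transfer from an enol ester): the acryloyl-enzyme formed from 2 should be intercepted only by the unhindered primary alcohol of 1, because this lipase does not accept phenols as acyl acceptors, while the released vinyl alcohol tautomerises to acetaldehyde and the neutral medium with a radical inhibitor protects the acrylate double bond.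

**Step 2**
Reactants: 3 2-(4-hydroxyphenyl)ethyl acrylate; 4 tricosanoic acid
Product: 5 2-(4-hydroxyphenyl)ethyl pentacosanoate
Conditions: 4 (1.5 equiv), 9-(2-chlorophenyl)acridine (10 mol%), Cu(MeCN)4BF4 (10 mol%), degassed CH2Cl2, 400 nm LEDs, 25 °C
Reagents that add atoms: none
Why: Decarboxylative Giese (radical conjugate) addition under acridine/copper dual photocatalysis: acid 4 hydrogen-bonds to the acridine nitrogen, excitation of this complex triggers proton-coupled electron transfer to give the acridinyl radical and an acyloxy radical, which loses CO2 to the primary docosyl radical; this nucleophilic radical adds to the CH2 terminus (C3) of acrylate 3, and the resulting C2 radical, stabilised by the ester carbonyl, is captured by Cu(I) and then reduced and protonated with the electron and proton stored in the acridinyl radical, which regenerates both catalysts without a stoichiometric reagent. The closest known reaction type is the visible-light direct decarboxylative conjugate addition of unactivated aliphatic carboxylic acids, primary fatty acids included, to acrylate esters. No ring is closed and no stereocentre is created, so neither a closure mode nor a stereocontrol element is involved. Three selectivities are needed: attack at C3 only, secured by conjugation of C2=C3 with the C1 carbonyl and by the lack of substituents at C3; a single addition instead of telomerisation, secured by fast copper-mediated reduction of the electrophilic C2 radical and by keeping 3 the limiting partner; and activation of the CO2H group in the presence of the phenol, expected because only the much more acidic carboxylic acid forms the photoactive hydrogen-bonded complex and because O–H abstraction from a 4-alkylphenol by a primary alkyl radical is slower than its addition to an acrylate. The nonpolar solvent should keep the C23 acid in solution, and the step should deliver the complete C25 chain and the free phenol, that is, the target, in one operation.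

**Compound list**
1 | tyrosol [4-(2-hydroxyethyl)phenol] | OCCc1ccc(O)cc1 | starting material
2 | vinyl acrylate (ethenyl prop-2-enoate) | C=CC(=O)OC=C | starting material
3 | 2-(4-hydroxyphenyl)ethyl acrylate (tyrosyl acrylate) | C=CC(=O)OCCc1ccc(O)cc1 | intermediate
4 | tricosanoic acid | CCCCCCCCCCCCCCCCCCCCCCC(=O)O | starting material
5 | 2-(4-hydroxyphenyl)ethyl pentacosanoate | CCCCCCCCCCCCCCCCCCCCCCCCC(=O)OCCc1ccc(O)cc1 | target

**Step count and risks**
Total step count: 2. Longest linear sequence: 2 steps (1 → 3 → 5). The route has only two steps, so both are ranked and no third step exists.

Risk 1, step 2 (key step). The unprotected phenol may divert the open-shell cycle: proton-coupled electron transfer from the phenolic O–H to the excited acridine, hydrogen-atom transfer to the docosyl radical, or coupling of phenoxyl radicals. Chain growth of the C2 radical onto further acrylate is a second concern. The fallback keeps the same C3–C4 bond formation but takes the phenol out of the radical step. It sets out from 4 and 2: the decarboxylative radical addition of 4 to vinyl acrylate 2 under the step-2 conditions should give vinyl pentacosanoate F1, because the acrylate C=C is far more reactive toward a nucleophilic alkyl radical than the enol-ester C=C. F1 would then act as an irreversible acyl donor in a Novozym 435-catalysed transesterification with tyrosol 1 (MTBE, 45 °C), a well-known type of selective acylation of the primary alcohol of tyrosol by fatty acid vinyl esters. The sequence comes back to the route at 5.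

Risk 2, step 1. The acrylate double bond may be lost during acylation or isolation (oxa-Michael addition of the phenol or the alcohol, radical oligomerisation on concentration), or the acyl transfer may stall through deactivation of the enzyme by acetaldehyde. The fallback activates the alcohol instead of the acyl donor. It sets out from 1: Mitsunobu esterification with acrylic acid (PPh3 and DIAD premixed at 0 °C in THF so that no free phosphine meets the acrylic acid, then 1 and acrylic acid, 0 °C) should esterify only the primary alcohol, since the carboxylic acid is far more acidic than the phenol and is the preferred pronucleophile. No new intermediate is made and the route is rejoined at 3.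

**Further compounds**
F1 | step 2 | vinyl pentacosanoate | CCCCCCCCCCCCCCCCCCCCCCCCC(=O)OC=C
F0 | step 1 | none | none
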